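Everything rests on disconnecting C10–C11, the bond shared by the cyclopentane (C10–C14) and the eleven-membered ring and flanked by the exocyclic C1=CH2. An intramolecular Hosomi–Sakurai reaction lets C11 of a (Z)-allylsilane (C11=C1–CH2SiMe3) add to the β-carbon C10 of a C8 enone. One operation closes the cis-fused cyclopentane, sets C10 and C11, unveils C1=CH2 and leaves the C8 ketone for the later C7–C8 ring closure. The precursor is a 2-methylcyclohex-2-enone whose quaternary C14 carries the full citronellol-derived chain; its C14/C15 stereocentres come from Wieland–Miescher ketone.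

Key step: step 19

Remark: ring carbons carry the numbers C1–C16 of the target SMILES; β is the face of the six-membered ring that bears the C14 methyl (convex face of the hydrindane), α the opposite face.
Remark: the allylsilane is made as the (Z)-isomer (CH2SiMe3 cis to C12), so that the small CH2–Si arm, not the branched C2 carbinol, points under the ring during closure; C2/C16 carry TES and C15 TBS so that three acetates and one free hydroxyl can be told apart at the end.
Assumption: stereocentres that are erased later (epoxide carbons in 4, 5, 9, 10; C9 in 7; C8 in 11 and 16; C2 in 16; the ozonide carbon in 14) arise as mixtures and are written without descriptors; 1 and 12 are bought enantiopure.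

Step 1
Reactants: 1 (S)-Wieland–Miescher ketone
Product: 2 (4aS,5S)-5-hydroxy-4a-methyl-4,4a,5,6,7,8-hexahydronaphthalen-2(3H)-one
Conditions: NaBH4 (0.3 equiv), EtOH, −10 °C
Reagents that add atoms: none
Why: Chemoselective borohydride reduction: the saturated C15 ketone reacts before the conjugated one and hydride enters anti to the angular methyl, so the C15 hydroxyl is set cis (β) to the C14 methyl.

Step 2
Reactants: 2 (4aS,5S)-5-hydroxy-4a-methyl-4,4a,5,6,7,8-hexahydronaphthalen-2(3H)-one
Product: 3 (4aS,5S)-5-(tert-butyldimethylsilyloxy)-4a-methyl-4,4a,5,6,7,8-hexahydronaphthalen-2(3H)-one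
Conditions: TBSCl, imidazole, DMF, rt
Reagents that add atoms: tert-butyldimethylsilyl chloride, CC(C)(C)[Si](C)(C)Cl
Why: Silyl ether formation; the neopentyl OTBS is hindered enough to outlast the later removal of two TES groups.

Step 3
Reactants: 3 (4aS,5S)-5-(tert-butyldimethylsilyloxy)-4a-methyl-4,4a,5,6,7,8-hexahydronaphthalen-2(3H)-one
Product: 4 epoxy ketone of 3 (epoxide across C1–C10, both faces)
Conditions: 30% H2O2, aq. NaOH, MeOH, 0 °C → rt
Reagents that add atoms: hydrogen peroxide, OO
Why: Weitz–Scheffer nucleophilic epoxidation of the enone; the epoxide configuration is irrelevant because both carbons lose it in step 4.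

Step 4
Reactants: 4 epoxy ketone of 3
Product: 6 (2R,3S)-2-(but-3-yn-1-yl)-3-(tert-butyldimethylsilyloxy)-2-methylcyclohexan-1-one, via epoxy tosylhydrazone 5 (not isolated)
Conditions: TsNHNH2, AcOH–CH2Cl2 (1:1), −20 °C → rt
Reagents that add atoms: p-toluenesulfonyl hydrazide (atoms only in 5), Cc1ccc(cc1)S(=O)(=O)NN
Why: Eschenmoser–Tanabe fragmentation: the epoxy tosylhydrazone opens and expels sulfinate and N2, cleaving C1–C10 to give the C10 ketone and the C11≡C1 terminal alkyne with C14 and C15 untouched.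

Step 5
Reactants: 6 (2R,3S)-2-(but-3-yn-1-yl)-3-(tert-butyldimethylsilyloxy)-2-methylcyclohexan-1-one
Product: 7 (2R,3S)-2-(but-3-yn-1-yl)-3-(tert-butyldimethylsilyloxy)-2,6-dimethylcyclohexan-1-one (both C6 epimers)
Conditions: LDA (1.05 equiv), THF, −78 °C; MeI, −78 → 0 °C
Reagents that add atoms: iodomethane, CI
Why: Enolate alkylation: C14 is quaternary, so the ketone can enolise only towards C9, which is methylated (C9 configuration is irrelevant).

Step 6
Reactants: 7 (2R,3S)-2-(but-3-yn-1-yl)-3-(tert-butyldimethylsilyloxy)-2,6-dimethylcyclohexan-1-one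
Product: 8 (5S,6R)-6-(but-3-yn-1-yl)-5-(tert-butyldimethylsilyloxy)-2,6-dimethylcyclohex-2-en-1-one
Conditions: IBX (2.5 equiv), DMSO–toluene, 70 °C
Reagents that add atoms: none
Why: IBX-mediated α,β-dehydrogenation of a ketone; the only enolisable side gives the endocyclic C8=C9 2-methyl enone.

Step 7
Reactants: 8 (5S,6R)-6-(but-3-yn-1-yl)-5-(tert-butyldimethylsilyloxy)-2,6-dimethylcyclohex-2-en-1-one
Product: 9 2,3-epoxide of 8 (C8–C9 epoxide, both faces)
Conditions: 30% H2O2, NaOH (cat.), MeOH, 0 °C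
Reagents that add atoms: hydrogen peroxide, OO
Why: Weitz–Scheffer epoxidation of an α-methyl enone at its unhindered β-carbon C8 (carvone-type substrate); the epoxide face is irrelevant.

Step 8
Reactants: 9 2,3-epoxide of 8
Product: 11 (4S,5S)-4-(but-3-yn-1-yl)-5-(tert-butyldimethylsilyloxy)-2,4-dimethylcyclohex-2-en-1-ol (both C1 epimers), via epoxy hydrazone 10 (not isolated)
Conditions: N2H4·H2O (3 equiv), AcOH (cat.), MeOH, 0 °C → rt
Reagents that add atoms: hydrazine (atoms only in 10), NN
Why: Wharton transposition: the epoxy hydrazone opens to a vinyl diazene that loses N2, moving oxygen to C8 and the double bond to C9=C10 (C8 configuration is irrelevant).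

Step 9
Reactants: 12 (S)-citronellol
Product: 13 (S)-3,7-dimethyloct-6-en-1-yl pivalate
Conditions: PivCl, pyridine, DMAP (cat.), CH2Cl2, 0 °C
Reagents that add atoms: pivaloyl chloride, CC(C)(C)C(Cl)=O
Why: Acylation of the primary alcohol with an acid chloride.

Step 10
Reactants: 13 (S)-3,7-dimethyloct-6-en-1-yl pivalate
Product: 15 (S)-3-methyl-6-oxohexyl pivalate, via ozonide 14 (not isolated)
Conditions: O3, CH2Cl2, −78 °C; Me2S, −78 °C → rt
Reagents that add atoms: ozone, [O-][O+]=O
Why: Ozonolysis of the trisubstituted alkene with reductive work-up gives the C2 aldehyde; the C5 stereocentre is not involved.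

Step 11
Reactants: 11 (4S,5S)-4-(but-3-yn-1-yl)-5-(tert-butyldimethylsilyloxy)-2,4-dimethylcyclohex-2-en-1-ol; 15 (S)-3-methyl-6-oxohexyl pivalate
Product: 16 C8/C2 diol: cyclohexenol 11 joined at C1 of the alkyne to C2 of 15 (propargylic alcohol, both C2 epimers; C7 pivalate)
Conditions: n-BuLi (2.1 equiv), THF, −78 °C; then 15, −78 °C
Reagents that add atoms: none
Why: Acetylide addition to an aldehyde: the alkoxide/acetylide dianion adds to the aldehyde much faster than to the pivalate (the C2 mixture is corrected in steps 12–13).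

Step 12
Reactants: 16 C8/C2 diol
Product: 17 C8 enone / C2 ynone
Conditions: Dess–Martin periodinane (3 equiv), NaHCO3, CH2Cl2, rt
Reagents that add atoms: none
Why: Dess–Martin oxidation of the allylic and the propargylic alcohol in one operation, which also erases the two unwanted stereocentres.

Step 13
Reactants: 17 C8 enone / C2 ynone
Product: 18 (2R)-propargylic alcohol enone
Conditions: (R,R)-TsDPEN–Ru(p-cymene) amido catalyst (3 mol%), i-PrOH, rt
Reagents that add atoms: none
Why: Noyori asymmetric transfer hydrogenation: the ynone is far more reactive than the hindered α-methyl enone, and the (R,R)-catalyst delivers hydride to give the (2R)-alcohol.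

Step 14
Reactants: 18 (2R)-propargylic alcohol enone
Product: 19 (2R)-propargylic alcohol, 16α-hydroxy enone (C16–OH trans to C15–OTBS)
Conditions: KHMDS (2.2 equiv), THF, −78 °C; 2-(phenylsulfonyl)-3-phenyloxaziridine; AcOH quench at −78 °C
Reagents that add atoms: 2-(phenylsulfonyl)-3-phenyloxaziridine, O=S(=O)(N1OC1c1ccccc1)c1ccccc1
Why: Davis oxidation of the C8–C16 potassium enolate (the only enolate possible, C14 being quaternary); the oxidant enters anti to the adjacent C15 silyloxy group, setting C16 α.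

Step 15
Reactants: 19 (2R)-propargylic alcohol, 16α-hydroxy enone
Product: 20 (Z)-alkenylstannane: C11H=C1(SnBu3)–C2H(OH), tin cis to C12
Conditions: [Cp*RuCl]4 (2.5 mol%), Bu3SnH (1.1 equiv), CH2Cl2, rt
Reagents that add atoms: tributyltin hydride, CCCC[SnH](CCCC)CCCC
Why: Ruthenium-catalysed trans-hydrostannation of a propargylic alcohol: the free C2 hydroxyl steers tin to the proximal carbon C1 and H and Sn add trans, which fixes the alkene geometry.

Step 16
Reactants: 20 (Z)-alkenylstannane
Product: 21 (Z)-alkenyl iodide diol: C11H=C1(I)–C2H(OH), iodine cis to C12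
Conditions: I2 (1.1 equiv), CH2Cl2, 0 °C
Reagents that add atoms: iodine, II
Why: Iododestannylation, which proceeds with retention of alkene geometry.

Step 17
Reactants: 21 (Z)-alkenyl iodide diol
Product: 22 (Z)-alkenyl iodide, C2 and C16 bis-TES ether
Conditions: TESOTf (2.5 equiv), 2,6-lutidine, CH2Cl2, −78 °C
Reagents that add atoms: triethylsilyl triflate, CC[Si](CC)(CC)OS(=O)(=O)C(F)(F)F
Why: Silylation of both secondary alcohols with a silyl triflate and a hindered base.

Step 18
Reactants: 22 (Z)-alkenyl iodide bis-TES ether; 23 (trimethylsilyl)methylmagnesium chloride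
Product: 24 cyclisation precursor: 2-methylcyclohex-2-enone (C8=O, C9(Me)=C10H) with C14 (Me β; chain α), C15 β-OTBS, C16 α-OTES and chain C13–C12–C11H=C1(CH2SiMe3)–C2H(OTES)–C3–C4–C5H(Me)–C6–C7–OPiv, (Z), (2R,5S)
Conditions: 23 + ZnCl2, THF, 0 °C; then 22, Pd(PPh3)4 (5 mol%), THF, 45 °C
Reagents that add atoms: none
Why: Negishi coupling with retention of geometry; the organozinc reagent does not touch the enone, the α-silyloxy ketone or the pivalate.

Step 19
Reactants: 24 cyclisation precursor
Product: 25 cis-hydrindan-8-one: C10–C11 bond formed, C1=CH2, H10 β, H11 β (C1 α, cis to C9), C9 methyl α, protecting groups as in 24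
Conditions: EtAlCl2 (3 equiv), CH2Cl2, −78 → −40 °C; aq. NaHCO3
Reagents that add atoms: none
Why: EtAlCl2 binds the C8 carbonyl and the γ-carbon C11 of the allylsilane attacks the β-carbon C10 anti to silicon (SE2′); the β-silyl cation at C1 gives up Me3Si+ to chloride, leaving C1=CH2 and a C8–C9 aluminium enolate that is protonated from the convex β-face on work-up (C9 is temporary). This is the intramolecular Hosomi–Sakurai conjugate addition known for 4-tethered cyclohexenones, which delivers cis-hydrindanones. The cyclopentane C10–C11–C12–C13–C14 closes in the 5-exo-trig mode (C9 of the enone and C1 of the allylsilane both stay outside the new ring). C10 is controlled by the three-atom tether, which can reach C10 only from the α-face on which it leaves C14 (cis fusion), and C11 by the endo (synclinal) arrangement in which C1 lies under the six-membered ring, cis to C9. The step needs this endo/exo selectivity: the (Z)-geometry puts only the CH2–Si arm (silicon pointing away) beneath the ring next to the axial C16 oxygen, whereas the exo alternative would press the branched C2 carbinol against the C9 methyl. The silyl ethers and the pivalate should tolerate the aprotic aluminium Lewis acid at low temperature.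

Step 20
Reactants: 25 cis-hydrindan-8-one
Product: 26 C8 enol triflate (C8=C9 tetrasubstituted)
Conditions: KHMDS (1.2 equiv), THF, −78 °C; PhNTf2
Reagents that add atoms: N-phenylbis(trifluoromethanesulfonimide), O=S(=O)(N(c1ccccc1)S(=O)(=O)C(F)(F)F)C(F)(F)F
Why: Enol triflate formation: the hindered amide should remove the convex C9–H rather than the C16–H that carries the silyloxy group, and the tetrasubstituted enolate is trapped on oxygen.

Step 21
Reactants: 26 C8 enol triflate
Product: 27 C7 primary alcohol (enol triflate)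
Conditions: DIBAL-H (2.5 equiv), CH2Cl2, −78 °C
Reagents that add atoms: none
Why: Hydride reduction of the pivalate ester to the primary alcohol; enol triflate and silyl ethers are inert at −78 °C.

Step 22
Reactants: 27 C7 primary alcohol
Product: 28 C7 aldehyde (enol triflate)
Conditions: Dess–Martin periodinane, NaHCO3, CH2Cl2, 0 °C → rt
Reagents that add atoms: none
Why: Dess–Martin oxidation of a primary alcohol to the aldehyde under buffered conditions.

Step 23
Reactants: 28 C7 aldehyde
Product: 29 tricyclic (7S)-allylic alcohol (C7–C8 bond closed; C2/C16 OTES, C15 OTBS)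
Conditions: CrCl2 (10 equiv), NiCl2 (0.1 equiv), DMSO–THF, 2 mM, rt
Reagents that add atoms: none
Why: Nozaki–Hiyama–Kishi reaction: nickel inserts into the C8–OTf bond, chromium(III) takes over the alkenyl group and adds to the C7 aldehyde under high dilution, closing the eleven-membered ring; C7 is set by the conformation of the forming ring, the (7S) alcohol with oxygen on the periphery being expected but not secured.

Step 24
Reactants: 29 tricyclic (7S)-allylic alcohol
Product: 30 2,7,16-triol 15-TBS ether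
Conditions: HF·pyridine, pyridine, THF, 0 °C
Reagents that add atoms: none
Why: Selective desilylation: buffered HF·pyridine cleaves the two secondary TES ethers while the neopentyl C15 OTBS survives.

Step 25
Reactants: 30 2,7,16-triol 15-TBS ether
Product: 31 2,7,16-triacetate 15-TBS ether
Conditions: Ac2O, pyridine, DMAP (cat.), CH2Cl2, rt
Reagents that add atoms: acetic anhydride, CC(=O)OC(C)=O
Why: DMAP-catalysed acetylation of the three secondary allylic alcohols.

Step 26
Reactants: 31 2,7,16-triacetate 15-TBS ether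
Product: 32 CNP0318778.1
Conditions: HF·pyridine (excess), THF, 0 °C → rt
Reagents that add atoms: none
Why: Acidic fluoride cleaves the remaining TBS ether, and the acidic medium avoids acetyl migration from O16 to O15.

Compound list
1 | (S)-Wieland–Miescher ketone, (8aS)-8a-methyl-3,4,8,8a-tetrahydronaphthalene-1,6(2H,7H)-dione | C[C@]12CCC(=O)C=C1CCCC2=O | starting material
2 | (4aS,5S)-5-hydroxy-4a-methyl-4,4a,5,6,7,8-hexahydronaphthalen-2(3H)-one | C[C@]12CCC(=O)C=C1CCC[C@@H]2O | intermediate
3 | (4aS,5S)-5-(tert-butyldimethylsilyloxy)-4a-methyl-4,4a,5,6,7,8-hexahydronaphthalen-2(3H)-one | C[C@]12CCC(=O)C=C1CCC[C@@H]2O[Si](C)(C)C(C)(C)C | intermediate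
4 | epoxy ketone of 3 (C1–C10 epoxide, both faces) | C[C@]12CCC(=O)C3OC13CCC[C@@H]2O[Si](C)(C)C(C)(C)C | intermediate
5 | tosylhydrazone of 4 | Cc1ccc(cc1)S(=O)(=O)NN=C1CC[C@]2(C)[C@@H](O[Si](C)(C)C(C)(C)C)CCCC23OC13 | intermediate (not isolated)
6 | (2R,3S)-2-(but-3-yn-1-yl)-3-(tert-butyldimethylsilyloxy)-2-methylcyclohexan-1-one | C#CCC[C@@]1(C)C(=O)CCC[C@@H]1O[Si](C)(C)C(C)(C)C | intermediate
7 | (2R,3S)-2-(but-3-yn-1-yl)-3-(tert-butyldimethylsilyloxy)-2,6-dimethylcyclohexan-1-one (C6 epimers) | C#CCC[C@@]1(C)C(=O)C(C)CC[C@@H]1O[Si](C)(C)C(C)(C)C | intermediate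
8 | (5S,6R)-6-(but-3-yn-1-yl)-5-(tert-butyldimethylsilyloxy)-2,6-dimethylcyclohex-2-en-1-one | C#CCC[C@@]1(C)C(=O)C(C)=CC[C@@H]1O[Si](C)(C)C(C)(C)C | intermediate
9 | 2,3-epoxide of 8 (both faces) | C#CCC[C@@]1(C)C(=O)C2(C)OC2C[C@@H]1O[Si](C)(C)C(C)(C)C | intermediate
10 | hydrazone of 9 | C#CCC[C@@]1(C)C(=NN)C2(C)OC2C[C@@H]1O[Si](C)(C)C(C)(C)C | intermediate (not isolated)
11 | (4S,5S)-4-(but-3-yn-1-yl)-5-(tert-butyldimethylsilyloxy)-2,4-dimethylcyclohex-2-en-1-ol (C1 epimers) | C#CCC[C@@]1(C)C=C(C)C(O)C[C@@H]1O[Si](C)(C)C(C)(C)C | intermediate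
12 | (S)-citronellol | CC(C)=CCC[C@H](C)CCO | starting material
13 | (S)-3,7-dimethyloct-6-en-1-yl pivalate | CC(C)=CCC[C@H](C)CCOC(=O)C(C)(C)C | intermediate
14 | ozonide of 13 (5,5-dimethyl-1,2,4-trioxolane) | CC1(C)OOC(CC[C@H](C)CCOC(=O)C(C)(C)C)O1 | intermediate (not isolated)
15 | (S)-3-methyl-6-oxohexyl pivalate | O=CCC[C@H](C)CCOC(=O)C(C)(C)C | intermediate
16 | C8/C2 diol (cyclohexenol with propargylic alcohol chain, C7 pivalate; C2 and C8 epimers) | CC1=C[C@](C)(CCC#CC(O)CC[C@H](C)CCOC(=O)C(C)(C)C)[C@@H](O[Si](C)(C)C(C)(C)C)CC1O | intermediate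
17 | C8 enone / C2 ynone | CC1=C[C@](C)(CCC#CC(=O)CC[C@H](C)CCOC(=O)C(C)(C)C)[C@@H](O[Si](C)(C)C(C)(C)C)CC1=O | intermediate
18 | (2R)-propargylic alcohol enone | CC1=C[C@](C)(CCC#C[C@H](O)CC[C@H](C)CCOC(=O)C(C)(C)C)[C@@H](O[Si](C)(C)C(C)(C)C)CC1=O | intermediate
19 | (2R)-propargylic alcohol, 16α-hydroxy enone | CC1=C[C@](C)(CCC#C[C@H](O)CC[C@H](C)CCOC(=O)C(C)(C)C)[C@@H](O[Si](C)(C)C(C)(C)C)[C@H](O)C1=O | intermediate
20 | (Z)-alkenylstannane diol (SnBu3 on C1, cis to C12) | CC1=C[C@](C)(CC/C=C(\[Sn](CCCC)(CCCC)CCCC)[C@H](O)CC[C@H](C)CCOC(=O)C(C)(C)C)[C@@H](O[Si](C)(C)C(C)(C)C)[C@H](O)C1=O | intermediate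
21 | (Z)-alkenyl iodide diol (I on C1, cis to C12) | CC1=C[C@](C)(CC/C=C(\I)[C@H](O)CC[C@H](C)CCOC(=O)C(C)(C)C)[C@@H](O[Si](C)(C)C(C)(C)C)[C@H](O)C1=O | intermediate
22 | (Z)-alkenyl iodide, C2/C16 bis-TES ether | CC1=C[C@](C)(CC/C=C(\I)[C@H](O[Si](CC)(CC)CC)CC[C@H](C)CCOC(=O)C(C)(C)C)[C@@H](O[Si](C)(C)C(C)(C)C)[C@H](O[Si](CC)(CC)CC)C1=O | intermediate
23 | (trimethylsilyl)methylmagnesium chloride | C[Si](C)(C)C[Mg]Cl | starting material
24 | cyclisation precursor, (Z)-allylsilane 2-methylcyclohexenone | CC1=C[C@](C)(CC/C=C(\C[Si](C)(C)C)[C@H](O[Si](CC)(CC)CC)CC[C@H](C)CCOC(=O)C(C)(C)C)[C@@H](O[Si](C)(C)C(C)(C)C)[C@H](O[Si](CC)(CC)CC)C1=O | intermediate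
25 | cis-hydrindan-8-one with C1 methylene and full chain (C9 methyl α) | C=C([C@H](O[Si](CC)(CC)CC)CC[C@H](C)CCOC(=O)C(C)(C)C)[C@@H]1CC[C@]2(C)[C@@H](O[Si](C)(C)C(C)(C)C)[C@H](O[Si](CC)(CC)CC)C(=O)[C@H](C)[C@H]12 | intermediate
26 | C8 enol triflate | C=C([C@H](O[Si](CC)(CC)CC)CC[C@H](C)CCOC(=O)C(C)(C)C)[C@@H]1CC[C@]2(C)[C@@H](O[Si](C)(C)C(C)(C)C)[C@H](O[Si](CC)(CC)CC)C(OS(=O)(=O)C(F)(F)F)=C(C)[C@H]12 | intermediate
27 | C7 primary alcohol (enol triflate) | C=C([C@H](O[Si](CC)(CC)CC)CC[C@H](C)CCO)[C@@H]1CC[C@]2(C)[C@@H](O[Si](C)(C)C(C)(C)C)[C@H](O[Si](CC)(CC)CC)C(OS(=O)(=O)C(F)(F)F)=C(C)[C@H]12 | intermediate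
28 | C7 aldehyde (enol triflate) | C=C([C@H](O[Si](CC)(CC)CC)CC[C@H](C)CC=O)[C@@H]1CC[C@]2(C)[C@@H](O[Si](C)(C)C(C)(C)C)[C@H](O[Si](CC)(CC)CC)C(OS(=O)(=O)C(F)(F)F)=C(C)[C@H]12 | intermediate
29 | tricyclic (7S)-allylic alcohol, C2/C16 OTES, C15 OTBS | C=C1[C@H](O[Si](CC)(CC)CC)CC[C@H](C)C[C@H](O)C2=C(C)[C@@H]3[C@H]1CC[C@]3(C)[C@@H](O[Si](C)(C)C(C)(C)C)[C@@H]2O[Si](CC)(CC)CC | intermediate
30 | 2,7,16-triol 15-TBS ether | C=C1[C@H](O)CC[C@H](C)C[C@H](O)C2=C(C)[C@@H]3[C@H]1CC[C@]3(C)[C@@H](O[Si](C)(C)C(C)(C)C)[C@@H]2O | intermediate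
31 | 2,7,16-triacetate 15-TBS ether | C=C1[C@H](OC(C)=O)CC[C@H](C)C[C@H](OC(C)=O)C2=C(C)[C@@H]3[C@H]1CC[C@]3(C)[C@@H](O[Si](C)(C)C(C)(C)C)[C@@H]2OC(C)=O | intermediate
32 | CNP0318778.1 | C=C1[C@H](OC(C)=O)CC[C@H](C)C[C@H](OC(C)=O)C2=C(C)[C@@H]3[C@H]1CC[C@]3(C)[C@@H](O)[C@@H]2OC(C)=O | target

Total step count: 26. Longest linear sequence: 24 steps (steps 1–8 and 11–26, from 1).

Steps most likely to fail

Step 19. The allylsilane may react through the exo arrangement, with C1 turned away from the six-membered ring, which means poor facial selectivity at C11; protodesilylation may also compete. The fallback is a temporary silicon tether that holds C1 on the α-face. It sets out from 21: Negishi coupling as in step 18, run on the free diol, should give the allylsilane diol F1. Treatment with i-Pr2SiCl2 and imidazole in DMF under high dilution should link O2 to O16 as the eleven-membered silylene F2. EtAlCl2 should then close the ring transannularly to the silylene-bridged hydrindanone F3. HF·pyridine should free the diol ketone F4, and TESOTf/2,6-lutidine brings the route back to 25.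

Step 23. Closure of the strained ring may be slow, and facial selectivity at C7 may be poor. The fallback replaces macrocyclic control by reagent control. It sets out from 28: the same Ni/Cr coupling is expected to give, beside 29, the (7R)-epimer F5. The mixture is oxidised with Dess–Martin periodinane to the macrocyclic C7 enone F6, and Corey–Bakshi–Shibata reduction with the (R)-oxazaborolidine and catecholborane should return to 29.

Step 8. Hydrazone formation at the C10 carbonyl, which sits between the quaternary C14 and the methyl-bearing epoxide carbon, may be slower than opening of the epoxide by hydrazine. The fallback moves the oxygen with hydride and titanium(III) instead. It sets out from 9: NaBH4/CeCl3 should reduce the ketone to the epoxy alcohol F7, and MsCl/Et3N should give the epoxy mesylate F8. Cp2TiCl (from Cp2TiCl2 and Zn, THF) should open the epoxide homolytically at C9 and eliminate the mesylate, coming back to 11.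

Further compounds
F1 | step 19 | (Z)-allylsilane C2/C16 diol | CC1=C[C@](C)(CC/C=C(\C[Si](C)(C)C)[C@H](O)CC[C@H](C)CCOC(=O)C(C)(C)C)[C@@H](O[Si](C)(C)C(C)(C)C)[C@H](O)C1=O
F2 | step 19 | O2,O16-diisopropylsilylene-tethered precursor | CC1=C[C@](C)(CC/C=C(\C[Si](C)(C)C)[C@H](O[Si]2(C(C)C)C(C)C)CC[C@H](C)CCOC(=O)C(C)(C)C)[C@@H](O[Si](C)(C)C(C)(C)C)[C@H](O2)C1=O
F3 | step 19 | silylene-bridged cis-hydrindan-8-one | C=C([C@H](O[Si]3(C(C)C)C(C)C)CC[C@H](C)CCOC(=O)C(C)(C)C)[C@@H]1CC[C@]2(C)[C@@H](O[Si](C)(C)C(C)(C)C)[C@H](O3)C(=O)[C@H](C)[C@H]12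
F4 | step 19 | C2/C16 diol cis-hydrindan-8-one | C=C([C@H](O)CC[C@H](C)CCOC(=O)C(C)(C)C)[C@@H]1CC[C@]2(C)[C@@H](O[Si](C)(C)C(C)(C)C)[C@H](O)C(=O)[C@H](C)[C@H]12
F5 | step 23 | (7R)-epimer of 29 | C=C1[C@H](O[Si](CC)(CC)CC)CC[C@H](C)C[C@@H](O)C2=C(C)[C@@H]3[C@H]1CC[C@]3(C)[C@@H](O[Si](C)(C)C(C)(C)C)[C@@H]2O[Si](CC)(CC)CC
F6 | step 23 | macrocyclic C7 enone | C=C1[C@H](O[Si](CC)(CC)CC)CC[C@H](C)CC(=O)C2=C(C)[C@@H]3[C@H]1CC[C@]3(C)[C@@H](O[Si](C)(C)C(C)(C)C)[C@@H]2O[Si](CC)(CC)CC
F7 | step 8 | epoxy alcohol (C10 carbinol, C8–C9 epoxide) | C#CCC[C@@]1(C)C(O)C2(C)OC2C[C@@H]1O[Si](C)(C)C(C)(C)C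
F8 | step 8 | epoxy mesylate | C#CCC[C@@]1(C)C(OS(C)(=O)=O)C2(C)OC2C[C@@H]1O[Si](C)(C)C(C)(C)C
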